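**Plan**
1. Retrosynthetic cuts: the two senecioate C–O bonds; the C7=C8 unsaturation; C5–C10 (cyclobutane); C4–C5 and C8–C9 together (cyclohexene, made through an O3–Si–O6 link); C4=C9 (metathesis); C2–C3 (aldol).
2. Forward order: the acyclic chain by aldol addition, the cycloheptenone by ring-closing metathesis, the cyclohexene by a silicon-tethered [4+2], then, once the silicon link is cut, the cyclobutane by Norrish–Yang closure, and last the enone and the esters.
3. Enabling feature: in the cycloadduct O3 (on C3) and the oxygen on C6 flank the new C4–C5 bond on the same face, so one silicon atom joins them in a seven-membered ring C3–O–Si–O–C6–C5–C4. In the final cage C3 and C6 lie on opposite faces of the cyclobutane C4–C5–C10–C9, so this ring has to be opened before C5–C10 is formed.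
4. Stereochemistry: C3 from a reagent-controlled boron aldol; C1 from a 1,3-anti Evans–Tishchenko reduction; C4 and C9 from tether-directed, suprafacial cycloaddition; C5 and C10 from the geometry of the cage.

Key step: step 8

Assumption: ring carbons are numbered C1–C11 in the order of the target SMILES (C1 and C3 ester carbinols, C4 quaternary, C6 ketone, C7=C8, C11 CMe2); this numbering is used in all descriptive names.
Assumption: (−)-Ipc2BCl is taken as the antipode that gives the 3R aldol; if its sense is the opposite, (+)-Ipc2BCl is used.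

**Route**

Step 1
Reactants: 1 3,3-dimethylpentane-2,4-dione; 2 methacrolein
Product: 3 (6R)-6-hydroxy-3,3,7-trimethyloct-7-ene-2,4-dione
Conditions: (−)-Ipc2BCl, Et3N, Et2O, 0 °C; then 2, −78 → −20 °C; H2O2, pH 7 buffer, MeOH, 0 °C
Reagents that add atoms: none
Why: Ipc2BCl-mediated boron aldol of a methyl ketone, in which the isopinocampheyl ligands differentiate the aldehyde faces and set C3 (R), while the symmetrical dione can enolise only at a methyl group.

Step 2
Reactants: 3 (6R)-6-hydroxy-3,3,7-trimethyloct-7-ene-2,4-dione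
Product: 4 (3R,5R)-5-hydroxy-2,6,6-trimethyl-7-oxooct-1-en-3-yl acetate
Conditions: MeCHO (3 equiv), SmI2 (0.2 equiv), THF, −10 °C
Reagents that add atoms: acetaldehyde, CC=O
Why: Evans–Tishchenko reduction, in which the samarium-bound hemiacetal on O3 delivers hydride to the C1 ketone through a chair-like bicyclic transition state, giving the 1,3-anti diol with O3 acetylated and O1 free; the C10 ketone has no β-hydroxyl until this transfer is over, and the hindered O1 alkoxide then formed should react more slowly.

Step 3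
Reactants: 4 (3R,5R)-5-hydroxy-2,6,6-trimethyl-7-oxooct-1-en-3-yl acetate
Product: 5 (3R,5R)-5-[tert-butyl(dimethyl)silyl]oxy-2,6,6-trimethyl-7-oxooct-1-en-3-yl acetate
Conditions: TBSOTf, 2,6-lutidine, CH2Cl2, −78 → 0 °C
Reagents that add atoms: tert-butyldimethylsilyl trifluoromethanesulfonate, CC(C)(C)[Si](C)(C)OS(=O)(=O)C(F)(F)F
Why: Silyl triflate silylation of the neopentylic C1 hydroxyl, with the acetate keeping O3 distinguished.

Step 4
Reactants: 5 (3R,5R)-5-[tert-butyl(dimethyl)silyl]oxy-2,6,6-trimethyl-7-oxooct-1-en-3-yl acetate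
Product: 6 (4R,6R)-4-[tert-butyl(dimethyl)silyl]oxy-6-hydroxy-3,3,7-trimethyloct-7-en-2-one
Conditions: K2CO3 (0.3 equiv), MeOH, 0 °C
Reagents that add atoms: none
Why: Base-catalysed methanolysis (transesterification) of the acetate frees O3 quickly at low temperature, which limits silyl migration, and the quaternary C11 excludes β-elimination of the silyloxy group.

Step 5
Reactants: 6 (4R,6R)-4-[tert-butyl(dimethyl)silyl]oxy-6-hydroxy-3,3,7-trimethyloct-7-en-2-one
Product: 9 (5R,7R)-5-[tert-butyl(dimethyl)silyl]oxy-7-hydroxy-4,4,8-trimethylnona-1,8-dien-3-one, via Mannich base 7 (not isolated), via trimethylammonium iodide 8 (not isolated)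
Conditions: LiN(iPr)2 (2.2 equiv), THF, −78 °C; CH2=NMe2+ I−, −78 → −20 °C; aqueous work-up; MeI, CH2Cl2, 20 °C; aq. NaHCO3, CH2Cl2, 20 °C
Reagents that add atoms: N,N-dimethylmethaniminium iodide (Eschenmoser's salt), C=[N+](C)C.[I-]
Why: Mannich methylenation of a methyl ketone: the C10 ketone can enolise only towards its methyl group (C9), the enolate adds to the iminium salt, and quaternisation followed by Hofmann-type elimination gives the vinyl ketone.

Step 6
Reactants: 9 (5R,7R)-5-[tert-butyl(dimethyl)silyl]oxy-7-hydroxy-4,4,8-trimethylnona-1,8-dien-3-one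
Product: 10 (4R,6R)-6-[tert-butyl(dimethyl)silyl]oxy-4-hydroxy-3,7,7-trimethylcyclohept-2-en-1-one
Conditions: second-generation Hoveyda–Grubbs catalyst RuCl2(H2IMes)(=CH-C6H4-2-OiPr) (5 mol %), PhMe (0.005 M), 80 °C
Reagents that add atoms: none
Why: Ring-closing metathesis between the vinyl ketone and the 1,1-disubstituted alkene closes the seven-membered ring as the trisubstituted C4=C9 enone with loss of ethene, helped by the gem-dimethyl group and tolerated by the free allylic hydroxyl.

Step 7
Reactants: 10 (4R,6R)-6-[tert-butyl(dimethyl)silyl]oxy-4-hydroxy-3,7,7-trimethylcyclohept-2-en-1-one; 11 (E)-pent-3-en-2-one; 12 dichlorodi(propan-2-yl)silane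
Product: 14 (4R,6R)-6-[tert-butyl(dimethyl)silyl]oxy-4-{[(3E)-penta-1,3-dien-2-yloxy]di(propan-2-yl)silyl}oxy-3,7,7-trimethylcyclohept-2-en-1-one, via chlorosilyl dienol ether 13 (not isolated)
Conditions: 11, LiN(iPr)2, THF, −78 °C; added to 12, THF, −78 → 0 °C; then 10, imidazole, CH2Cl2, 0 → 20 °C
Reagents that add atoms: none
Why: Kinetic enolisation of the enone at its methyl group and O-silylation by the dichlorosilane give the chlorosilyl dienol ether, which then silylates the C3 hydroxyl (unsymmetrical silyl acetal formation); the isopropyl groups make the product robust enough to purify.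

Step 8
Reactants: 14 (4R,6R)-6-[tert-butyl(dimethyl)silyl]oxy-4-{[(3E)-penta-1,3-dien-2-yloxy]di(propan-2-yl)silyl}oxy-3,7,7-trimethylcyclohept-2-en-1-one
Product: 15 silicon-bridged cycloadduct (cis-fused cyclohexene/cycloheptanone; O3–Si(iPr)2–O6 siloxane ring; C6=C7 enol ether)
Conditions: PhMe (0.01 M), BHT (0.1 equiv), sealed tube, 170 °C
Reagents that add atoms: none
Why: A thermal, concerted but asynchronous [4+2] joins the nucleophilic diene terminus C5 to the enone β-carbon C4 and the methyl-bearing terminus C8 to the α-carbon C9; because the tether sits on the internal diene carbon (through O6) this is a type 2 intramolecular Diels–Alder reaction, the closest known class being silyl-acetal-tethered cycloadditions of 2-silyloxydienes. The cyclohexene ring is closed by the cycloaddition itself, and the seven-membered ring C3–O–Si–O–C6–C5–C4 is closed by the new C4–C5 bond as the bridging ring of a bicyclo[4.3.1] unit with a bridgehead enol ether. C4 is set because the three-atom O–Si–O link cannot reach the far face of the alkene, so C5 is delivered syn to O3. C9 follows from suprafacial addition to the ring alkene, which gives the cis ring fusion (C9–H cis to the C4 methyl). C8 is set by the tether, which forces C3 and therefore C10 under the diene (endo) and so places the outside methyl of the E-diene cis to C10; this centre is removed in step 16. The step needs face and regiochemical control; the tether supplies both, and the polarity of the 2-oxygenated diene and the enone agrees with it.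

Step 9
Reactants: 15 silicon-bridged cycloadduct
Product: 16 hydroxy diketone (cis-fused bicycle; C3–OH; C6 and C10 ketones; C1–OTBS)
Conditions: HF·pyridine, pyridine, THF, 0 °C
Reagents that add atoms: none
Why: Fluoride-mediated desilylation cleaves both Si–O bonds of the dialkoxysilane and the enol is protonated at C7, while the hindered secondary TBS ether should survive the buffered reagent; the link is removed here because one silicon cannot span C3 and C6 once they lie on opposite faces of the cyclobutane.

Step 10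
Reactants: 16 hydroxy diketone
Product: 17 O3-triethylsilyl ether of 16
Conditions: TESOTf, 2,6-lutidine, CH2Cl2, −78 °C
Reagents that add atoms: triethylsilyl trifluoromethanesulfonate, CC[Si](CC)(CC)OS(=O)(=O)C(F)(F)F
Why: Silyl triflate silylation of the C3 hydroxyl, which also adds bulk next to C5.

Step 11
Reactants: 17 O3-triethylsilyl ether of 16
Product: 18 C6=C7 triethylsilyl enol ether of 17
Conditions: LiN(iPr)2 (1.1 equiv), TESCl (in situ), THF, −78 °C
Reagents that add atoms: chlorotriethylsilane, CC[Si](Cl)(CC)CC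
Why: Kinetic enolisation with in situ silyl trapping should remove a C7 proton (next to the tertiary C8) in preference to a C5 proton (next to the quaternary C4 and the C3 silyl ether) or the shielded tertiary C9–H.

Step 12
Reactants: 18 C6=C7 triethylsilyl enol ether of 17
Product: 19 tricyclic cyclobutanol (C5–C10 bond; C10–OH)
Conditions: hν (≥ 300 nm, Pyrex filter), degassed C6H6/t-BuOH, 20 °C
Reagents that add atoms: none
Why: Norrish–Yang cyclisation: the n,π* excited C10 ketone abstracts the allylic C5 hydrogen through a six-membered transition state and the 1,4-biradical closes C5–C10; the masked C6 carbonyl excludes retro-aldol opening, and C5 and C10 can only adopt the cage configuration because C10 bridges C5 and C9 from the face that carries it.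

Step 13
Reactants: 19 tricyclic cyclobutanol
Product: 20 methyl oxalate of 19
Conditions: ClC(O)CO2Me, DMAP, pyridine, CH2Cl2, 0 → 20 °C
Reagents that add atoms: methyl 2-chloro-2-oxoacetate, COC(=O)C(Cl)=O
Why: DMAP-catalysed acylation of the tertiary cyclobutanol by a highly electrophilic acid chloride, without forming a free alkoxide that could open the 2-alkenylcyclobutanol.

Step 14
Reactants: 20 methyl oxalate of 19
Product: 21 deoxygenated tricycle (C10–H; C6=C7 silyl enol ether)
Conditions: Bu3SnH, AIBN (cat.), PhMe, 110 °C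
Reagents that add atoms: none
Why: Radical deoxygenation of a tertiary methyl oxalate (Barton–McCombie type): stannyl radical addition and C–O scission give the C10 cyclobutyl radical, which can take hydrogen only from outside the cage, so C10 keeps its configuration.

Step 15
Reactants: 21 deoxygenated tricycle
Product: 22 C7 bromo ketone (Br cis to the C8 methyl)
Conditions: NBS, NaHCO3, THF, −78 → 0 °C
Reagents that add atoms: N-bromosuccinimide, O=C1CCC(=O)N1Br
Why: Electrophilic bromination of the silyl enol ether is regiospecific for C7, and bromine should enter anti to the C4 bridge, whose methyl group points at C7, which places it cis to the C8 methyl and trans to C8–H.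

Step 16
Reactants: 22 C7 bromo ketone
Product: 23 enone with C1–OTBS and C3–OTES
Conditions: Li2CO3, LiBr, DMF, 120 °C
Reagents that add atoms: none
Why: Dehydrobromination of the α-bromo ketone by anti elimination (E2) of the trans C8–H; enolisation towards the bridgehead C5 is forbidden, so only the C7=C8 enone can form and the C8 stereocentre disappears.

Step 17
Reactants: 23 enone with C1–OTBS and C3–OTES
Product: 24 enone diol
Conditions: HF·pyridine, THF, 0 → 20 °C
Reagents that add atoms: none
Why: Fluoride-mediated desilylation removes both silyl ethers and leaves the enone and cyclobutane untouched.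

Step 18
Reactants: 24 enone diol
Product: 25 CNP0105062.1 (C1,C3-bis(3-methylbut-2-enoate) of 24)
Conditions: 3-methylbut-2-enoyl chloride (excess), DMAP, pyridine, CH2Cl2, 0 → 40 °C
Reagents that add atoms: 3-methylbut-2-enoyl chloride, CC(C)=CC(Cl)=O
Why: DMAP-catalysed acylation of both hindered secondary alcohols, with pyridine in place of a trialkylamine to limit vinylketene formation and deconjugation of the acyl group.

**Compound list**
1 | 3,3-dimethylpentane-2,4-dione | CC(=O)C(C)(C)C(C)=O | starting material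
2 | methacrolein | CC(=C)C=O | starting material
3 | (6R)-6-hydroxy-3,3,7-trimethyloct-7-ene-2,4-dione | CC(=O)C(C)(C)C(=O)C[C@@H](O)C(C)=C | intermediate
4 | (3R,5R)-5-hydroxy-2,6,6-trimethyl-7-oxooct-1-en-3-yl acetate | CC(=O)C(C)(C)[C@H](O)C[C@@H](OC(C)=O)C(C)=C | intermediate
5 | (3R,5R)-5-[tert-butyl(dimethyl)silyl]oxy-2,6,6-trimethyl-7-oxooct-1-en-3-yl acetate | CC(=O)C(C)(C)[C@H](O[Si](C)(C)C(C)(C)C)C[C@@H](OC(C)=O)C(C)=C | intermediate
6 | (4R,6R)-4-[tert-butyl(dimethyl)silyl]oxy-6-hydroxy-3,3,7-trimethyloct-7-en-2-one | CC(=O)C(C)(C)[C@H](O[Si](C)(C)C(C)(C)C)C[C@@H](O)C(C)=C | intermediate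
7 | (5R,7R)-5-[tert-butyl(dimethyl)silyl]oxy-1-(dimethylamino)-7-hydroxy-4,4,8-trimethylnon-8-en-3-one (Mannich base) | CN(C)CCC(=O)C(C)(C)[C@H](O[Si](C)(C)C(C)(C)C)C[C@@H](O)C(C)=C | intermediate
8 | N-methyl ammonium iodide of 7 | C[N+](C)(C)CCC(=O)C(C)(C)[C@H](O[Si](C)(C)C(C)(C)C)C[C@@H](O)C(C)=C.[I-] | intermediate
9 | (5R,7R)-5-[tert-butyl(dimethyl)silyl]oxy-7-hydroxy-4,4,8-trimethylnona-1,8-dien-3-one | C=CC(=O)C(C)(C)[C@H](O[Si](C)(C)C(C)(C)C)C[C@@H](O)C(C)=C | intermediate
10 | (4R,6R)-6-[tert-butyl(dimethyl)silyl]oxy-4-hydroxy-3,7,7-trimethylcyclohept-2-en-1-one | CC(C)(C)[Si](C)(C)O[C@@H]1C[C@@H](O)C(C)=CC(=O)C1(C)C | intermediate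
11 | (E)-pent-3-en-2-one | C/C=C/C(C)=O | starting material
12 | dichlorodi(propan-2-yl)silane | CC(C)[Si](Cl)(Cl)C(C)C | starting material
13 | chloro[(3E)-penta-1,3-dien-2-yloxy]di(propan-2-yl)silane | C/C=C/C(=C)O[Si](Cl)(C(C)C)C(C)C | intermediate
14 | (4R,6R)-6-[tert-butyl(dimethyl)silyl]oxy-4-{[(3E)-penta-1,3-dien-2-yloxy]di(propan-2-yl)silyl}oxy-3,7,7-trimethylcyclohept-2-en-1-one | CC(C)(C)[Si](C)(C)O[C@@H]1C[C@@H](O[Si](C(C)C)(C(C)C)OC(=C)/C=C/C)C(C)=CC(=O)C1(C)C | intermediate
15 | silicon-bridged cycloadduct: cis-fused cyclohexene/cycloheptanone (C4 methyl cis to C9–H), O3 and O6 joined by Si(iPr)2, C6=C7 enol ether, C8 methyl cis to C10, C10 ketone, C1–OTBS | CC(C)(C)[Si](C)(C)O[C@@H]1C[C@@H](O[Si]3(C(C)C)C(C)C)[C@@]2(C)CC(O3)=C[C@@H](C)[C@H]2C(=O)C1(C)C | intermediate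
16 | hydroxy diketone: cis-fused bicycle with C3–OH, C6 and C10 ketones, C1–OTBS | CC(C)(C)[Si](C)(C)O[C@@H]1C[C@@H](O)[C@@]2(C)CC(=O)C[C@@H](C)[C@H]2C(=O)C1(C)C | intermediate
17 | O3-triethylsilyl ether of 16 | CC(C)(C)[Si](C)(C)O[C@@H]1C[C@@H](O[Si](CC)(CC)CC)[C@@]2(C)CC(=O)C[C@@H](C)[C@H]2C(=O)C1(C)C | intermediate
18 | C6=C7 triethylsilyl enol ether of 17 | CC(C)(C)[Si](C)(C)O[C@@H]1C[C@@H](O[Si](CC)(CC)CC)[C@@]2(C)CC(O[Si](CC)(CC)CC)=C[C@@H](C)[C@H]2C(=O)C1(C)C | intermediate
19 | tricyclic cyclobutanol: C5–C10 bond, C10–OH, C6=C7 silyl enol ether | CC(C)(C)[Si](C)(C)O[C@@H]1C[C@@H](O[Si](CC)(CC)CC)[C@@]2(C)[C@@H]3C(O[Si](CC)(CC)CC)=C[C@@H](C)[C@H]2[C@]3(O)C1(C)C | intermediate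
20 | methyl oxalate of 19 | CC(C)(C)[Si](C)(C)O[C@@H]1C[C@@H](O[Si](CC)(CC)CC)[C@@]2(C)[C@@H]3C(O[Si](CC)(CC)CC)=C[C@@H](C)[C@H]2[C@]3(OC(=O)C(=O)OC)C1(C)C | intermediate
21 | deoxygenated tricycle: C10–H, C6=C7 silyl enol ether | CC(C)(C)[Si](C)(C)O[C@@H]1C[C@@H](O[Si](CC)(CC)CC)[C@@]2(C)[C@@H]3C(O[Si](CC)(CC)CC)=C[C@@H](C)[C@H]2[C@@H]3C1(C)C | intermediate
22 | C7 bromo ketone (Br cis to the C8 methyl) | CC(C)(C)[Si](C)(C)O[C@@H]1C[C@@H](O[Si](CC)(CC)CC)[C@@]2(C)[C@@H]3C(=O)[C@@H](Br)[C@@H](C)[C@H]2[C@@H]3C1(C)C | intermediate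
23 | enone with C1–OTBS and C3–OTES | CC(C)(C)[Si](C)(C)O[C@@H]1C[C@@H](O[Si](CC)(CC)CC)[C@@]2(C)[C@@H]3C(=O)C=C(C)[C@H]2[C@@H]3C1(C)C | intermediate
24 | enone diol | O[C@@H]1C[C@@H](O)[C@@]2(C)[C@@H]3C(=O)C=C(C)[C@H]2[C@@H]3C1(C)C | intermediate
25 | CNP0105062.1 | CC(C)=CC(=O)O[C@@H]1C[C@@H](OC(=O)C=C(C)C)[C@@]2(C)[C@@H]3C(=O)C=C(C)[C@H]2[C@@H]3C1(C)C | target

**Step count and risks**
Total steps: 18. Longest linear sequence: 18 (1 → 25; the dienyl chlorosilane is made and used in the flask in step 7).

Step 8. The cycloaddition onto a trisubstituted β-methyl enone may be slower than thermal decay of the dienyl silyl ether (protodesilylation, polymerisation). The fallback sets out from 10 and returns at 16. O3 is acylated by the acylketene released from 2,2-dimethyl-6-[(E)-prop-1-enyl]-1,3-dioxin-4-one (PhMe, 110 °C) to give the β-keto ester F1. Cs2CO3 in MeCN then brings about an anionic double Michael annulation: C5 adds to C4 in a 5-exo closure that can only give the cis-fused γ-lactone, hence the same C4 configuration, and the C9 enolate so formed adds to C8, giving the keto lactone F2. LiOH opens the lactone to the β-keto acid F3, which loses CO2 on mild acidification and warming to give 16. The C8 methyl is expected cis to C10 as in 16 if the second addition closes through the same folded arrangement; this centre becomes sp2 in step 16 in any case.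

Step 12. The excited ketone may be lost through α-cleavage at C10–C11, through fragmentation of the 1,4-biradical across C4–C9, through closure of the allyl radical at C7 instead of C5, or through capture by the enol ether. The fallback sets out from 17 and returns at 21; it also removes the regiochemical demand of step 11. The C6 ketone, the less hindered of the two, is converted into the dioxolane F4 (ethylene glycol, PPTS, PhH, reflux). Irradiation as in step 12 then passes through a localised C5 radical and gives the cyclobutanol ketal F5. Acylation as in step 13 gives the oxalate F6, and Bu3SnH/AIBN gives the deoxygenated ketal F7. PPTS in wet acetone releases the ketone F8, and TESOTf/Et3N gives 21 (and restores the O3 silyl ether if it was lost), because with C5 now a bridgehead only the C6=C7 enol ether can form.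

Step 14. Hydrogen transfer to the strained C10 cyclobutyl radical may be outrun by β-scission of the ring, and the preceding acylation of the hindered tertiary alcohol may stall. The fallback sets out from 19 and returns at 21. Deprotonation with n-BuLi (THF, −78 °C) and phosphorylation with ClP(O)(NMe2)2 give the phosphorodiamidate F9. Lithium in EtNH2/t-BuOH/THF at 0 °C then cleaves the C10–O bond by two-electron reduction, so that the short-lived radical is reduced to the carbanion and protonated before it can fragment.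

**Further compounds**
F1 | step 8 | O3 (E)-3-oxohex-4-enoate of 10 | CC(C)(C)[Si](C)(C)O[C@@H]1C[C@@H](OC(=O)CC(=O)/C=C/C)C(C)=CC(=O)C1(C)C
F2 | step 8 | keto lactone (O3–C(=O)–C5 γ-lactone; C6 and C10 ketones) | CC(C)(C)[Si](C)(C)O[C@@H]1C[C@@H](OC3=O)[C@@]2(C)[C@@H]3C(=O)C[C@@H](C)[C@H]2C(=O)C1(C)C
F3 | step 8 | β-keto acid (C5–CO2H; C3–OH) | CC(C)(C)[Si](C)(C)O[C@@H]1C[C@@H](O)[C@@]2(C)[C@@H](C(=O)O)C(=O)C[C@@H](C)[C@H]2C(=O)C1(C)C
F4 | step 12 | C6 ethylene ketal of 17 | CC(C)(C)[Si](C)(C)O[C@@H]1C[C@@H](O[Si](CC)(CC)CC)[C@@]2(C)CC3(OCCO3)C[C@@H](C)[C@H]2C(=O)C1(C)C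
F5 | step 12 | cyclobutanol ketal (C5–C10 bond; C10–OH) | CC(C)(C)[Si](C)(C)O[C@@H]1C[C@@H](O[Si](CC)(CC)CC)[C@@]2(C)[C@@H]3C4(OCCO4)C[C@@H](C)[C@H]2[C@]3(O)C1(C)C
F6 | step 12 | methyl oxalate of F5 | CC(C)(C)[Si](C)(C)O[C@@H]1C[C@@H](O[Si](CC)(CC)CC)[C@@]2(C)[C@@H]3C4(OCCO4)C[C@@H](C)[C@H]2[C@]3(OC(=O)C(=O)OC)C1(C)C
F7 | step 12 | deoxygenated ketal (C10–H) | CC(C)(C)[Si](C)(C)O[C@@H]1C[C@@H](O[Si](CC)(CC)CC)[C@@]2(C)[C@@H]3C4(OCCO4)C[C@@H](C)[C@H]2[C@@H]3C1(C)C
F8 | step 12 | saturated C6 ketone of the cage | CC(C)(C)[Si](C)(C)O[C@@H]1C[C@@H](O[Si](CC)(CC)CC)[C@@]2(C)[C@@H]3C(=O)C[C@@H](C)[C@H]2[C@@H]3C1(C)C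
F9 | step 14 | C10 N,N,N',N'-tetramethylphosphorodiamidate of 19 | CC(C)(C)[Si](C)(C)O[C@@H]1C[C@@H](O[Si](CC)(CC)CC)[C@@]2(C)[C@@H]3C(O[Si](CC)(CC)CC)=C[C@@H](C)[C@H]2[C@]3(OP(=O)(N(C)C)N(C)C)C1(C)C
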